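(The data stem from a simulated flask with constants of no real substance, noise included.)

At early times the gamma run holds the right-handed substrate at 49.5% of the charge, while the left-handed substrate has dropped to 36.9% by 1.00 min. I follow this kinetic resolution in logarithms. The separation is the number of decades between [right-handed substrate] and [left-handed substrate]. An excess of 95% means a ratio of 39.0, so the separation needed is 1.59 decades.

all flasks: gas 45 mM (held)
- delta: left-handed substrate 0.10 M; right-handed substrate 0.10 M; precatalyst 0.5 mol%; run made earlier
- epsilon: left-handed substrate 0.10 M; right-handed substrate 0.10 M; precatalyst 0.75 mol%; run made earlier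
- gamma: left-handed substrate 0.15 M; right-handed substrate 0.15 M; precatalyst 1 mol%; run made earlier
- flask: left-handed substrate 0.10 M; right-handed substrate 0.10 M; precatalyst 1 mol%; time 6.0 min

| run | time / min | right-handed substrate / % | left-handed substrate / % |
|---|---|---|---|
| delta | 0.667 | 50.7 | 47.0 |
| delta | 1.33 | 48.3 | 38.9 |
| delta | 2.00 | 49.5 | 31.2 |
| delta | 2.50 | 48.8 | 24.4 |
| delta | 3.00 | 48.9 | 15.2 |
| delta | 4.00 | 46.5 | 5.3 |
| epsilon | 0.250 | 50.2 | 50.2 |
| epsilon | 0.500 | 49.5 | 48.2 |
| epsilon | 0.833 | 48.3 | 43.5 |
| epsilon | 1.33 | 48.6 | 33.4 |
| epsilon | 2.00 | 49.2 | 22.9 |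
| epsilon | 4.00 | 44.4 | 0 |
| gamma | 0.250 | 50.6 | 51.2 |
| gamma | 0.500 | 49.7 | 45.5 |
| gamma | 1.00 | 49.5 | 36.9 |
| gamma | 2.00 | 51.3 | 11.6 |
| gamma | 4.00 | 39.3 | 0 |

(standard deviation of a reading: 1 percentage point)

- whether the excess of right-handed substrate over left-handed substrate among what is left of the two reaches 95% by 6.0 min (yes / no)
- the highest excess of right-handed substrate over left-handed substrate among what is left of the two up to 6.0 min

- free catalyst is single-handed; left-handed substrate and right-handed substrate are mirror images of each other, charged as a racemate, each of them at the stated concentration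
- at the start none of reagent is dissolved
- steps that have been proposed: free catalyst + right-handed substrate <-> catalyst intermediate B; reagent + catalyst intermediate A -> free catalyst + left-handed product; reagent + catalyst intermediate B -> free catalyst + right-handed product; gas <-> reagent; precatalyst -> free catalyst; free catalyst + left-handed substrate <-> catalyst intermediate A; reagent -> decomposition product

Gamma reads 0.646 decades at 2.00 min, which is short of the target. With right-handed substrate near gamma's reading of 49.5%, I put the target for the flask at left-handed substrate of 1.27%. The flask has gamma's loading at a lower concentration, so I take gamma's pace for the early end of a bracket. That pace is 0.253 min⁻¹ as a share of the charge, and run straight on it gives 2.41 min. The flask has more precatalyst than epsilon at the same concentration, so I take epsilon's pace for the late end, as an estimate. That pace is 0.157 min⁻¹, which gives 3.38 min. The late end stands before 6.0 min, so I say yes.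

The forecast says yes, with a top of 99.9% and the excess “reached near 2.5–3 min”, which lies inside my bracket.

The flask gives yes and 100%, and reaches the excess at 2.85 min, between the two ends of my bracket.

    free catalyst + right-handed substrate ⇌ catalyst intermediate B (K = 3.52 L mol⁻¹, k = 1020 L mol⁻¹ s⁻¹)
    reagent + catalyst intermediate A → free catalyst + left-handed product (k = 36.7 L mol⁻¹ s⁻¹)
    reagent + catalyst intermediate B → free catalyst + right-handed product (k = 15.3 L mol⁻¹ s⁻¹)
    gas ⇌ reagent, rate k4*(csat - [reagent]) (kL = 0.373 s⁻¹)
    precatalyst → free catalyst (k = 0.0128 s⁻¹)
    free catalyst + left-handed substrate ⇌ catalyst intermediate A (K = 280 L mol⁻¹, k = 175 L mol⁻¹ s⁻¹)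
    reagent → decomposition product (k = 8.33 × 10⁻⁶ s⁻¹)

The flask gets there in about half of the time allowed. At 3.00 min it stands at 1.88 decades, past the 1.59 needed, with 45.9% right-handed substrate left. The half-life of reagent by the conversion of reagent + catalyst intermediate B into free catalyst + right-handed product is 18 min at 1.46 min and shorter, 4.0 min, at 6.00 min. At that last time the flask holds 0% left-handed substrate and 33.3% right-handed substrate.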